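**Strategy**

The route rests on one disconnection: the bond between the quaternary, methyl-bearing fusion carbon C1 and the lactone oxygen O2 of the 2,6-dioxabicyclo[3.3.0]octan-3-one. In the key step the tert-butyl ester carbonyl of an acyclic epoxy ester opens a Shi-derived trisubstituted epoxide at its tertiary carbon with inversion, closing the γ-lactone and fixing C1 by reagent control, independently of the remote ether carbon C7 (from (R)-2-methylglycidol). The step exploits that C1 is tertiary and that lactone and tetrahydrofuran rings share the C1–C5 bond in a cis fusion: once C1–O2 exists, mesylation, elimination and oxa-Michael closure of the tetrahydrofuran set C5 automatically.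

Key step: step 7

Remark: atom labels follow the bicycle numbering of the target (C1 fusion carbon with methyl, O2 lactone oxygen, C3 carbonyl, C5 fusion CH, O6 ether oxygen, C7 ether carbon with methyl and chain); BrZnCH2CO2tBu, LiC≡CH·ethylenediamine and the D-fructose-derived Shi ketone are taken as purchasable reagents.

**Route**

Step 1
Reactants: 1 (R)-2-methylglycidol [(2R)-(2-methyloxiran-2-yl)methanol]
Product: 2 (S)-2-methylglycidyl tosylate [(2S)-(2-methyloxiran-2-yl)methyl 4-methylbenzenesulfonate]
Conditions: TsCl, Et3N, DMAP (cat.), CH2Cl2, 0 °C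
Reagents that add atoms: 4-methylbenzenesulfonyl chloride, Cc1ccc(cc1)S(Cl)(=O)=O
Why: O-sulfonylation of the primary alcohol leaves the epoxide and its quaternary stereocentre untouched (the descriptor changes from R to S only through the priority change) and prepares the hydroxymethyl carbon to become the next epoxide terminus.

Step 2
Reactants: 2 (S)-2-methylglycidyl tosylate, 3 11-bromoundec-1-ene
Product: 6 (2S)-2-(dodec-11-en-1-yl)-2-methyloxirane, via undec-10-enylmagnesium bromide 4 (not isolated), via hydroxy tosylate 5 (not isolated)
Conditions: 3, Mg, THF, 45 °C; then CuI (10 mol%), 2, THF, −30 → 0 °C; then MeOH, K2CO3, rt (same flask)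
Reagents that add atoms: none
Why: Copper-catalysed Grignard opening occurs at the unhindered epoxide CH2 while the neopentyl-type tosylate resists direct displacement, and the tertiary alkoxide then expels tosylate in an intramolecular Williamson closure (epoxide transposition), so no bond to the stereocentre is broken and C7 of the target is carried over from 1.

Step 3
Reactants: 6 (2S)-2-(dodec-11-en-1-yl)-2-methyloxirane, 7 lithium acetylide–ethylenediamine complex
Product: 8 (4S)-4-methylhexadec-15-en-1-yn-4-ol
Conditions: LiC≡CH·H2NCH2CH2NH2 (3 equiv), DMSO, rt; H2O quench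
Reagents that add atoms: none
Why: SN2 opening of the 2,2-disubstituted epoxide by acetylide takes place only at the primary carbon and gives the homopropargylic tertiary alcohol without touching the stereocentre.

Step 4
Reactants: 8 (4S)-4-methylhexadec-15-en-1-yn-4-ol
Product: 10 (1E,4S)-1-iodo-2,4-dimethylhexadeca-1,15-dien-4-ol, via alkenylalane 9 (not isolated)
Conditions: Me3Al (3 equiv), Cp2ZrCl2 (0.5 equiv), CH2Cl2, 0 °C → rt; then I2, THF, −30 → 0 °C; aq. Na2S2O3, potassium sodium tartrate
Reagents that add atoms: trimethylaluminium, C[Al](C)C; iodine, II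
Why: Zirconium-catalysed Negishi carboalumination adds methyl and aluminium syn across the terminal alkyne with methyl on the internal carbon (the hydroxyl is carried as its aluminium alkoxide and the terminal alkene does not react), and iodinolysis with retention should give the (E)-alkenyl iodide.

Step 5
Reactants: 10 (1E,4S)-1-iodo-2,4-dimethylhexadeca-1,15-dien-4-ol, 11 (2-tert-butoxy-2-oxoethyl)zinc bromide
Product: 12 tert-butyl (3E,6S)-6-hydroxy-4,6-dimethyloctadeca-3,17-dienoate
Conditions: BrZnCH2CO2tBu (3 equiv), Pd(PPh3)4 (5 mol%), THF, 50 °C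
Reagents that add atoms: none
Why: Negishi cross-coupling of the alkenyl iodide with the Reformatsky zinc enolate forms the C(sp2)–C(sp3) bond with retention of the E geometry and, being free of base, should leave the β,γ-double bond out of conjugation.

Step 6
Reactants: 12 tert-butyl (3E,6S)-6-hydroxy-4,6-dimethyloctadeca-3,17-dienoate
Product: 13 tert-butyl 2-[(2R,3R)-3-[(2S)-2-hydroxy-2-methyltetradec-13-en-1-yl]-3-methyloxiran-2-yl]acetate
Conditions: D-fructose-derived Shi ketone (30 mol%), Oxone (KHSO5), K2CO3, Bu4NHSO4, Na2B4O7/Na2EDTA buffer, MeCN/CH2(OMe)2/H2O, 0 °C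
Reagents that add atoms: potassium peroxymonosulfate (from Oxone), [K+].[O-]S(=O)(=O)OO
Why: Shi asymmetric epoxidation, in which the chiral dioxirane attacks the electron-rich (E)-trisubstituted alkene through the spiro transition state on the face that gives the (2R,3R)-oxirane (the sense known for trans- and trisubstituted alkenes with this ketone), so both new stereocentres are reagent-controlled while the monosubstituted terminal alkene reacts far more slowly.

Step 7
Reactants: 13 tert-butyl 2-[(2R,3R)-3-[(2S)-2-hydroxy-2-methyltetradec-13-en-1-yl]-3-methyloxiran-2-yl]acetate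
Product: 14 (4R,5S)-4-hydroxy-5-[(2S)-2-hydroxy-2-methyltetradec-13-en-1-yl]-5-methyloxolan-2-one
Conditions: BF3·OEt2 (1.2 equiv), CH2Cl2, −78 → −20 °C; aq. NaHCO3
Reagents that add atoms: none
Why: BF3 coordinates the epoxide oxygen and lengthens its bond to the tertiary carbon; the ester carbonyl oxygen attacks that carbon from the face opposite the departing oxygen, and the resulting tert-butoxy-dihydrofuranylium ion loses 2-methylpropene to give the lactone. The closest known reaction type is the epoxidation–lactonization of β,γ-unsaturated acids to trans-β-hydroxy-γ-lactones, here with a tert-butyl ester as terminating nucleophile as in acid-triggered epoxide-opening cyclizations. The γ-lactone closes in the 5-endo mode at the epoxide, a borderline SN2 opening with tertiary-cation character, and the oxirane is consumed. The new quaternary stereocentre (C5 of the oxolanone, later C1 of the bicycle) arises by inversion of the (R)-configured epoxide carbon installed in step 6, so it is reagent-controlled and independent of the remote carbinol, while the secondary carbinol carbon keeps its epoxide configuration and is sacrificed in step 8. The step needs regioselectivity for the tertiary over the secondary epoxide carbon (the latter would give a β-lactone by 4-exo attack) and chemoselectivity over the tertiary hydroxyl, which could reach the tertiary carbon only through an oxetane and the secondary one only against the polarization of the epoxide; the methyl group on the epoxide and the spacing of the ester secure both. Stereospecific inversion instead of a free cation (hydride shift, scrambling) should be favoured by the low temperature and the intramolecular five-membered delivery.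

Step 8
Reactants: 14 (4R,5S)-4-hydroxy-5-[(2S)-2-hydroxy-2-methyltetradec-13-en-1-yl]-5-methyloxolan-2-one
Product: 17 (1S,5S,7S)-7-(dodec-11-en-1-yl)-1,7-dimethyl-2,6-dioxabicyclo[3.3.0]octan-3-one, via mesylate 15 (not isolated), via butenolide 16 (not isolated)
Conditions: MsCl, Et3N, CH2Cl2, 0 °C; then DBU, rt
Reagents that add atoms: none
Why: Selective sulfonylation of the secondary hydroxyl and E1cB elimination give the γ,γ-disubstituted butenolide, onto which the tertiary alkoxide adds in a 5-exo-trig oxa-Michael reaction; the tether can reach the β-carbon only from the face carrying its own CH2, so the cis ring fusion and the C5 configuration follow from the quaternary C1.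

Step 9
Reactants: 17 (1S,5S,7S)-7-(dodec-11-en-1-yl)-1,7-dimethyl-2,6-dioxabicyclo[3.3.0]octan-3-one, 18 4-iodophenol
Product: 20 plakortone N [(1S,5S,7S)-7-[12-(4-hydroxyphenyl)dodecyl]-1,7-dimethyl-2,6-dioxabicyclo[3.3.0]octan-3-one], via B-alkyl-9-BBN adduct 19 (not isolated)
Conditions: 9-BBN, THF, 0 °C → rt; then 18, Pd(dppf)Cl2 (5 mol%), Cs2CO3, DMF/H2O, 50 °C; dilute HCl work-up
Reagents that add atoms: none
Why: Anti-Markovnikov hydroboration of the only alkene with 9-BBN followed by B-alkyl Suzuki–Miyaura coupling with the aryl iodide joins C(sp3)–C(sp2) without touching a stereocentre, and the acidic work-up should re-close any lactone opened by the base.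

**Compound list**

1 | (R)-2-methylglycidol | C[C@@]1(CO)CO1 | starting material
2 | (S)-2-methylglycidyl tosylate | C[C@@]1(COS(=O)(=O)c2ccc(C)cc2)CO1 | intermediate
3 | 11-bromoundec-1-ene | C=CCCCCCCCCCBr | starting material
4 | undec-10-enylmagnesium bromide | C=CCCCCCCCCC[Mg]Br | intermediate
5 | (2S)-2-hydroxy-2-methyltetradec-13-en-1-yl 4-methylbenzenesulfonate | C[C@@](O)(COS(=O)(=O)c1ccc(C)cc1)CCCCCCCCCCC=C | intermediate
6 | (2S)-2-(dodec-11-en-1-yl)-2-methyloxirane | C[C@]1(CCCCCCCCCCC=C)CO1 | intermediate
7 | lithium acetylide–ethylenediamine complex | [Li]C#C.NCCN | starting material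
8 | (4S)-4-methylhexadec-15-en-1-yn-4-ol | C[C@](O)(CCCCCCCCCCC=C)CC#C | intermediate
9 | (E)-alkenyl(dimethyl)alane of 8 with the hydroxyl as its dimethylaluminium alkoxide | C[C@](O[Al](C)C)(CCCCCCCCCCC=C)C/C(C)=C/[Al](C)C | intermediate
10 | (1E,4S)-1-iodo-2,4-dimethylhexadeca-1,15-dien-4-ol | C[C@](O)(CCCCCCCCCCC=C)C/C(C)=C/I | intermediate
11 | (2-tert-butoxy-2-oxoethyl)zinc bromide | CC(C)(C)OC(=O)C[Zn]Br | starting material
12 | tert-butyl (3E,6S)-6-hydroxy-4,6-dimethyloctadeca-3,17-dienoate | C[C@](O)(CCCCCCCCCCC=C)C/C(C)=C/CC(=O)OC(C)(C)C | intermediate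
13 | tert-butyl 2-[(2R,3R)-3-[(2S)-2-hydroxy-2-methyltetradec-13-en-1-yl]-3-methyloxiran-2-yl]acetate | CC(C)(C)OC(=O)C[C@H]1O[C@]1(C)C[C@@](C)(O)CCCCCCCCCCC=C | intermediate
14 | (4R,5S)-4-hydroxy-5-[(2S)-2-hydroxy-2-methyltetradec-13-en-1-yl]-5-methyloxolan-2-one | O=C1C[C@@H](O)[C@](C)(C[C@@](C)(O)CCCCCCCCCCC=C)O1 | intermediate
15 | (2S,3R)-2-[(2S)-2-hydroxy-2-methyltetradec-13-en-1-yl]-2-methyl-5-oxooxolan-3-yl methanesulfonate | O=C1C[C@@H](OS(C)(=O)=O)[C@](C)(C[C@@](C)(O)CCCCCCCCCCC=C)O1 | intermediate
16 | (5S)-5-[(2S)-2-hydroxy-2-methyltetradec-13-en-1-yl]-5-methylfuran-2(5H)-one | O=C1C=C[C@](C)(C[C@@](C)(O)CCCCCCCCCCC=C)O1 | intermediate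
17 | (1S,5S,7S)-7-(dodec-11-en-1-yl)-1,7-dimethyl-2,6-dioxabicyclo[3.3.0]octan-3-one | C[C@]1(CCCCCCCCCCC=C)C[C@]2(C)OC(=O)C[C@@H]2O1 | intermediate
18 | 4-iodophenol | Oc1ccc(I)cc1 | starting material
19 | (1S,5S,7S)-7-[12-(9-borabicyclo[3.3.1]nonan-9-yl)dodecyl]-1,7-dimethyl-2,6-dioxabicyclo[3.3.0]octan-3-one | C[C@]1(CCCCCCCCCCCCB2C3CCCC2CCC3)C[C@]2(C)OC(=O)C[C@@H]2O1 | intermediate
20 | plakortone N, (1S,5S,7S)-7-[12-(4-hydroxyphenyl)dodecyl]-1,7-dimethyl-2,6-dioxabicyclo[3.3.0]octan-3-one | C[C@]1(CCCCCCCCCCCCc2ccc(O)cc2)C[C@]2(C)OC(=O)C[C@@H]2O1 | target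

**Step count**

Total steps: 9. Longest linear sequence: 9 (steps 1 to 9 from compound 1).

**Steps most likely to fail**

Step 7 (key step). Ionisation of the tertiary epoxide carbon may run ahead of ring closure, leading to hydride shift towards a ketone and erosion of the inversion, and the expelled tert-butyl cation may alkylate the substrate. The fallback sets out from 12 and changes both the nucleophile and the mode of activation. The tert-butyl ester would be cleaved first (TMSOTf, 2,6-lutidine, CH2Cl2, 0 °C; then K2CO3, MeOH/H2O and acidification, which also removes the transient silyl ether) to give (3E,6S)-6-hydroxy-4,6-dimethyloctadeca-3,17-dienoic acid F1. Shi epoxidation of this acid as its carboxylate under the buffer of step 6 should give 2-[(2R,3R)-3-[(2S)-2-hydroxy-2-methyltetradec-13-en-1-yl]-3-methyloxiran-2-yl]acetic acid F2, which would not be isolated. Acidification to pH 3 lets the free carboxylic acid open the oxirane at the tertiary carbon with inversion (the classical epoxidation–lactonization of β,γ-unsaturated acids, without Lewis acid and without cationic tert-butyl transfer). The route is rejoined at 14.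

Step 5. Protonolysis of the zinc enolate by the free tertiary hydroxyl, slow transmetalation to palladium, or migration of the new double bond into conjugation may spoil the coupling. The fallback sets out from 8 and introduces the two-carbon unit as an epoxide electrophile instead. Carboalumination as in step 4 gives 9, which is turned into its alanate with n-BuLi and opened with ethylene oxide to give (3E,6S)-4,6-dimethyloctadeca-3,17-diene-1,6-diol F3. Oxidation of the primary alcohol with TEMPO/PhI(OAc)2 in MeCN/H2O should pass through (3E,6S)-6-hydroxy-4,6-dimethyloctadeca-3,17-dienal F4, not isolated, to the acid F1 described above. tert-Butyl 2,2,2-trichloroacetimidate (cyclohexane/CH2Cl2, rt, no catalyst) then esterifies the carboxylic acid in preference to the tertiary alcohol, and the route is rejoined at 12.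

Step 9. Hydrolytic opening of the lactone under aqueous base, slow oxidative addition into the electron-rich iodophenoxide, or protodeboronation of the alkylborane may compromise the last step. The fallback sets out from 17 and replaces the boron chemistry by olefin metathesis. Cross-metathesis with an excess of 1-(benzyloxy)-4-vinylbenzene (second-generation Hoveyda–Grubbs catalyst, RuCl2(=CH-C6H4-2-OiPr)(H2IMes), CH2Cl2, 40 °C) should give (1S,5S,7S)-7-[(11E)-12-(4-benzyloxyphenyl)dodec-11-en-1-yl]-1,7-dimethyl-2,6-dioxabicyclo[3.3.0]octan-3-one F5. Hydrogenation (H2, Pd/C, EtOAc) then saturates the alkene and removes the benzyl group in one operation, arriving at 20.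

**Further compounds**

F1 | step 7 | (3E,6S)-6-hydroxy-4,6-dimethyloctadeca-3,17-dienoic acid | C[C@](O)(CCCCCCCCCCC=C)C/C(C)=C/CC(=O)O
F2 | step 7 | 2-[(2R,3R)-3-[(2S)-2-hydroxy-2-methyltetradec-13-en-1-yl]-3-methyloxiran-2-yl]acetic acid | OC(=O)C[C@H]1O[C@]1(C)C[C@@](C)(O)CCCCCCCCCCC=C
F3 | step 5 | (3E,6S)-4,6-dimethyloctadeca-3,17-diene-1,6-diol | C[C@](O)(CCCCCCCCCCC=C)C/C(C)=C/CCO
F4 | step 5 | (3E,6S)-6-hydroxy-4,6-dimethyloctadeca-3,17-dienal | C[C@](O)(CCCCCCCCCCC=C)C/C(C)=C/CC=O
F5 | step 9 | (1S,5S,7S)-7-[(11E)-12-(4-benzyloxyphenyl)dodec-11-en-1-yl]-1,7-dimethyl-2,6-dioxabicyclo[3.3.0]octan-3-one | C[C@]1(CCCCCCCCCC/C=C/c2ccc(OCc3ccccc3)cc2)C[C@]2(C)OC(=O)C[C@@H]2O1
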